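**Retrosynthetic overview**
1. Feature: in each 8-alkyl-7-methoxycoumarin the benzenoid atoms C8a(–O1), C8(alkyl) and C7(OMe) are C1, C2 and C3 of a 2-alkyl-3-methoxycyclohex-2-enone, and C4a is its alpha-prime carbon C6. Both benzene rings are therefore carried as cyclohexane-1,3-dione-derived carbocycles and aromatised late.
2. Last disconnections: the silyl ether (step 10), then both pyranone rings (O1–C2 and C3=C4) from bis(salicylaldehyde) 13 and Ph3P=C=C=O (step 9).
3. Key disconnection: both arene rings of 13 from the bis[6-(hydroxymethylene)-3-methoxycyclohex-2-enone] 11 by DDQ dehydrogenation; 11 comes from bis(vinylogous ester) 8 by twofold alpha-prime formylation.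
4. The ether C–O bond (tertiary carbon of unit B to the secondary oxygen of unit A) comes from (S)-epoxide 5 and (S)-allylic alcohol 6. Both derive from the one epoxide made by C2-prenylation of cyclohexane-1,3-dione, O-methylation and Shi epoxidation; its CH carbon becomes both stereocentres.
5. Ring order: the two carbocycles are present from step 1, become the two benzene rings together in step 8, and the two pyranone rings close together in step 9.

Key step: step 8

Remark: 3 is drawn as its diketo form and 11 as the chelated hydroxymethylene enol; the enantiomer of the D-fructose-derived Shi ketone is taken to be purchasable.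

**Step 1**
Reactants: 1 cyclohexane-1,3-dione; 2 prenyl bromide (1-bromo-3-methylbut-2-ene)
Product: 3 2-(3-methylbut-2-en-1-yl)cyclohexane-1,3-dione
Conditions: KOH (1 equiv), H2O, 0 °C → rt
Reagents that add atoms: none
Why: C-alkylation of the ambident dione enolate by a reactive allylic bromide in water, where hydrogen bonding to the enolate oxygens directs attack through C2 (classical aqueous-alkali allylation of a cyclic 1,3-dione).

**Step 2**
Reactants: 3 2-(3-methylbut-2-en-1-yl)cyclohexane-1,3-dione
Product: 4 3-methoxy-2-(3-methylbut-2-en-1-yl)cyclohex-2-en-1-one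
Conditions: Me2SO4, K2CO3, acetone, reflux
Reagents that add atoms: dimethyl sulfate, COS(=O)(=O)OC
Why: O-methylation of the vinylogous acid by a hard methylating agent (enol ether formation); the dione is symmetrical and C2 is already substituted, so a single vinylogous methyl ester should result.

**Step 3**
Reactants: 4 3-methoxy-2-(3-methylbut-2-en-1-yl)cyclohex-2-en-1-one
Product: 5 2-{[(2S)-3,3-dimethyloxiran-2-yl]methyl}-3-methoxycyclohex-2-en-1-one
Conditions: ent-Shi ketone (L-fructose-derived, 0.3 equiv), 2KHSO5·KHSO4·K2SO4, K2CO3, Bu4NHSO4 (cat.), MeCN–CH2(OMe)2–aq. Na2B4O7 buffer, 0 °C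
Reagents that add atoms: potassium peroxymonosulfate, [K+].[O-]S(=O)(=O)OO
Why: Shi asymmetric epoxidation, in which the chiral ketone-derived dioxirane delivers oxygen through a spiro transition state to one face of the electron-rich trisubstituted prenyl double bond; the L-series catalyst should set the S configuration at the epoxide CH carbon (the D-series catalyst gives R for alkenes of the type RCH2–CH=CMe2), and the electron-poor tetrasubstituted enone double bond is left alone.

**Step 4**
Reactants: 5 2-{[(2S)-3,3-dimethyloxiran-2-yl]methyl}-3-methoxycyclohex-2-en-1-one (one portion)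
Product: 6 2-[(2S)-2-hydroxy-3-methylbut-3-en-1-yl]-3-methoxycyclohex-2-en-1-one
Conditions: Et2AlCl + lithium 2,2,6,6-tetramethylpiperidide (4 equiv each, premixed), toluene, 0 °C; aq. KNaC4H4O6 work-up
Reagents that add atoms: none
Why: aluminium amide-promoted rearrangement of an epoxide to an allylic alcohol, in which aluminium binds the epoxide oxygen and the hindered amide removes a syn proton from a methyl group of the tertiary carbon through a cyclic transition state; only the tertiary C–O bond breaks, so the S configuration of the CH carbon is kept, and the excess reagent allows for reversible enolisation of the vinylogous ester.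

**Step 5**
Reactants: 5 2-{[(2S)-3,3-dimethyloxiran-2-yl]methyl}-3-methoxycyclohex-2-en-1-one; 6 2-[(2S)-2-hydroxy-3-methylbut-3-en-1-yl]-3-methoxycyclohex-2-en-1-one
Product: 7 2-[(2S)-2-{[(3S)-3-hydroxy-4-(2-methoxy-6-oxocyclohex-1-en-1-yl)-2-methylbutan-2-yl]oxy}-3-methylbut-3-en-1-yl]-3-methoxycyclohex-2-en-1-one
Conditions: 6 (3 equiv, excess recovered), BF3·OEt2 (1.2 equiv per vinylogous ester), CH2Cl2, −78 → −40 °C, 5 added slowly; Et3N quench
Reagents that add atoms: none
Why: Lewis acid-promoted alcoholysis of a trisubstituted epoxide at its tertiary carbon (borderline SN1 opening with Markovnikov regiochemistry); neither C–O bond at a stereogenic CH carbon is broken, so both S centres are carried over, and BF3 in excess keeps the vinylogous ester carbonyls complexed so that they should not compete as internal nucleophiles.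

**Step 6**
Reactants: 7 the hydroxy ether of step 5
Product: 8 2-[(2S)-2-{[(3S)-3-[(tert-butyldimethylsilyl)oxy]-4-(2-methoxy-6-oxocyclohex-1-en-1-yl)-2-methylbutan-2-yl]oxy}-3-methylbut-3-en-1-yl]-3-methoxycyclohex-2-en-1-one
Conditions: TBSOTf, 2,6-lutidine, CH2Cl2, −78 → 0 °C
Reagents that add atoms: tert-butyldimethylsilyl trifluoromethanesulfonate, CC(C)(C)[Si](C)(C)OS(=O)(=O)C(F)(F)F
Why: silylation of a hindered secondary alcohol with a silyl triflate and a non-nucleophilic base; the free hydroxyl would otherwise consume base in step 7 and add to the ketenylidene phosphorane in step 9.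

**Step 7**
Reactants: 8 the silyl ether of step 6; 9 ethyl formate
Product: 11 the bis[6-(hydroxymethylene)-3-methoxycyclohex-2-en-1-one] analogue of 8 (a chelated HO–CH= group on C6 of each ring; S,S), via bis(lithium dienolate) 10 (not isolated)
Conditions: LiN(iPr)2 (excess), THF, −78 °C; then HCO2Et, −78 → 0 °C; AcOH quench
Reagents that add atoms: none
Why: Stork–Danheiser kinetic deprotonation of each 3-methoxy-enone at the alpha-prime CH2 (C6) gives the cross-conjugated lithium dienolates, which undergo crossed Claisen formylation with ethyl formate; each product is held as its chelated enolate, which should prevent a second formylation.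

**Step 8**
Reactants: 11 the bis(hydroxymethylene) compound of step 7
Product: 13 3-[(2S)-2-{[(3S)-3-[(tert-butyldimethylsilyl)oxy]-4-(3-formyl-2-hydroxy-6-methoxyphenyl)-2-methylbutan-2-yl]oxy}-3-methylbut-3-en-1-yl]-2-hydroxy-4-methoxybenzaldehyde, via bis(formyldienone) 12 (not isolated)
Conditions: DDQ (2.1 equiv), 1,4-dioxane, rt
Reagents that add atoms: none
Why: Each β-keto aldehyde unit is present as its chelated enol; DDQ abstracts hydride from the ring CH2 (C5) allylic to the enol double bond, and the oxygen-stabilised cation loses a proton to give the cross-conjugated 6-formylcyclohexa-2,5-dienone 12, which tautomerises at once (C4–H to oxygen) to the 3-alkyl-2-hydroxy-4-methoxybenzaldehyde, so one equivalent of DDQ per ring is enough. The closest known reaction type is the DDQ dehydrogenation of 2-(hydroxymethylene) ketones to 2-formyl enones and of 6-(hydroxymethylene)cyclohex-2-enones to salicylaldehydes. No ring is closed and no stereocentre is formed; the two S centres are remote from the oxidised carbons. The step needs chemoselectivity for the enolised β-dicarbonyl over the allylic ether C–H, the isopropenyl group and the benzylic CH2 of the product. The enol is by far the most easily oxidised site and the hydrogen-bonded formyl phenol formed is deactivated, so a near-stoichiometric amount of DDQ at room temperature should stop at 13. The C3 methoxy group already distinguishes the two ring oxygens, so the phenol appears only at C1, the future C8a.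

**Step 9**
Reactants: 13 the bis(salicylaldehyde) of step 8; 14 (triphenylphosphoranylidene)ketene
Product: 16 8-[(2S)-2-{[(3S)-3-[(tert-butyldimethylsilyl)oxy]-4-(7-methoxy-2-oxo-2H-chromen-8-yl)-2-methylbutan-2-yl]oxy}-3-methylbut-3-en-1-yl]-7-methoxy-2H-chromen-2-one, via bis(phosphoranylideneacetate) 15 (not isolated)
Conditions: Ph3P=C=C=O (2.4 equiv), toluene, 110 °C
Reagents that add atoms: none
Why: Bestmann coumarin synthesis, in which each phenol adds to the ketene carbon of the cumulated ylide to give an aryl (triphenylphosphoranylidene)acetate whose stabilised ylide closes the pyranone ring by intramolecular Wittig olefination of the ortho formyl group; the formyl carbon becomes C4 and the ring enforces the cis alkene.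

**Step 10**
Reactants: 16 the silyl-protected bis-coumarin of step 9
Product: 17 8-[(2S)-2-{[(3S)-3-hydroxy-4-(7-methoxy-2-oxo-2H-chromen-8-yl)-2-methylbutan-2-yl]oxy}-3-methylbut-3-en-1-yl]-7-methoxy-2H-chromen-2-one (CNP0142500.1)
Conditions: Bu4NF, AcOH, THF, 0 °C → rt
Reagents that add atoms: none
Why: fluoride-induced cleavage of the silyl ether driven by Si–F bond formation, buffered with AcOH so that the lactones and the allylic tert-alkyl ether are not exposed to strong base; no stereocentre is touched.

**Compound list**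
1 | cyclohexane-1,3-dione | O=C1CCCC(=O)C1 | starting material
2 | prenyl bromide (1-bromo-3-methylbut-2-ene) | CC(C)=CCBr | starting material
3 | 2-(3-methylbut-2-en-1-yl)cyclohexane-1,3-dione | CC(C)=CCC1C(=O)CCCC1=O | intermediate
4 | 3-methoxy-2-(3-methylbut-2-en-1-yl)cyclohex-2-en-1-one | COC1=C(CC=C(C)C)C(=O)CCC1 | intermediate
5 | 2-{[(2S)-3,3-dimethyloxiran-2-yl]methyl}-3-methoxycyclohex-2-en-1-one | COC1=C(C[C@@H]2OC2(C)C)C(=O)CCC1 | intermediate
6 | 2-[(2S)-2-hydroxy-3-methylbut-3-en-1-yl]-3-methoxycyclohex-2-en-1-one | C=C(C)[C@H](CC1=C(OC)CCCC1=O)O | intermediate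
7 | 2-[(2S)-2-{[(3S)-3-hydroxy-4-(2-methoxy-6-oxocyclohex-1-en-1-yl)-2-methylbutan-2-yl]oxy}-3-methylbut-3-en-1-yl]-3-methoxycyclohex-2-en-1-one | C=C(C)[C@H](CC1=C(OC)CCCC1=O)OC(C)(C)[C@@H](O)CC1=C(OC)CCCC1=O | intermediate
8 | tert-butyldimethylsilyl ether of 7 (bis(vinylogous ester), S,S) | C=C(C)[C@H](CC1=C(OC)CCCC1=O)OC(C)(C)[C@@H](O[Si](C)(C)C(C)(C)C)CC1=C(OC)CCCC1=O | intermediate
9 | ethyl formate | CCOC=O | starting material
10 | bis(lithium dienolate) of 8 (O1–Li, C1=C6 in each ring) | C=C(C)[C@H](CC1=C(OC)CCC=C1O[Li])OC(C)(C)[C@@H](O[Si](C)(C)C(C)(C)C)CC1=C(OC)CCC=C1O[Li] | intermediate (not isolated)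
11 | bis[6-(hydroxymethylene)-3-methoxycyclohex-2-en-1-one] ether, silyl-protected (S,S; key-step precursor) | C=C(C)[C@H](CC1=C(OC)CC/C(=C/O)C1=O)OC(C)(C)[C@@H](O[Si](C)(C)C(C)(C)C)CC1=C(OC)CC/C(=C/O)C1=O | intermediate
12 | bis(6-formyl-3-methoxycyclohexa-2,5-dien-1-one) ether, silyl-protected (S,S) | C=C(C)[C@H](CC1=C(OC)CC=C(C=O)C1=O)OC(C)(C)[C@@H](O[Si](C)(C)C(C)(C)C)CC1=C(OC)CC=C(C=O)C1=O | intermediate (not isolated)
13 | 3-[(2S)-2-{[(3S)-3-[(tert-butyldimethylsilyl)oxy]-4-(3-formyl-2-hydroxy-6-methoxyphenyl)-2-methylbutan-2-yl]oxy}-3-methylbut-3-en-1-yl]-2-hydroxy-4-methoxybenzaldehyde (key-step product) | C=C(C)[C@H](Cc1c(OC)ccc(C=O)c1O)OC(C)(C)[C@@H](O[Si](C)(C)C(C)(C)C)Cc1c(OC)ccc(C=O)c1O | intermediate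
14 | (triphenylphosphoranylidene)ketene | O=C=C=P(c1ccccc1)(c1ccccc1)c1ccccc1 | starting material
15 | bis[aryl (triphenylphosphoranylidene)acetate] of 13 (both phenols acylated, formyl groups intact) | C=C(C)[C@H](Cc1c(OC)ccc(C=O)c1OC(=O)C=P(c1ccccc1)(c1ccccc1)c1ccccc1)OC(C)(C)[C@@H](O[Si](C)(C)C(C)(C)C)Cc1c(OC)ccc(C=O)c1OC(=O)C=P(c1ccccc1)(c1ccccc1)c1ccccc1 | intermediate (not isolated)
16 | 8-[(2S)-2-{[(3S)-3-[(tert-butyldimethylsilyl)oxy]-4-(7-methoxy-2-oxo-2H-chromen-8-yl)-2-methylbutan-2-yl]oxy}-3-methylbut-3-en-1-yl]-7-methoxy-2H-chromen-2-one | C=C(C)[C@H](Cc1c(OC)ccc2ccc(=O)oc12)OC(C)(C)[C@@H](O[Si](C)(C)C(C)(C)C)Cc1c(OC)ccc2ccc(=O)oc12 | intermediate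
17 | 8-[(2S)-2-{[(3S)-3-hydroxy-4-(7-methoxy-2-oxo-2H-chromen-8-yl)-2-methylbutan-2-yl]oxy}-3-methylbut-3-en-1-yl]-7-methoxy-2H-chromen-2-one | C=C(C)[C@H](Cc1c(OC)ccc2ccc(=O)oc12)OC(C)(C)[C@@H](O)Cc1c(OC)ccc2ccc(=O)oc12 | target

**Total step count:** 10. **Longest linear sequence:** 10 steps (1 → 17; epoxide 5 is used twice).

**Steps most likely to fail**

Step 5 (etherification). The vinylogous ester carbonyl next to the activated epoxide may close onto it faster than the hindered external alcohol arrives (cyclisation with loss of the O-methyl group), or a hydride shift to the isopropyl ketone (Meinwald rearrangement) may intervene, so that little ether forms. The fallback sets out from 6, with 2 and 1 as further inputs, and returns at 8. It uses a ring-free electrophile and attaches ring B afterwards through C2 of the dione. Prenyl bromide 2 with 4-methoxybenzyl alcohol and NaH should give 4-methoxybenzyl prenyl ether F1. The same ent-Shi epoxidation should give the (S)-epoxide F2, which has no carbonyl group that could take part. BF3·OEt2-promoted opening of F2 (in excess) by 6 at the tertiary carbon should give hydroxy ether F3. TBSOTf/2,6-lutidine should give its silyl ether F4, DDQ in wet CH2Cl2 the primary alcohol F5, and Dess–Martin periodinane the α-silyloxy aldehyde F6. Proline-catalysed reductive alkylation of cyclohexane-1,3-dione 1 with F6 and Hantzsch ester (Knoevenagel condensation, then conjugate hydride transfer) should give the 2-alkyl dione F7. Me2SO4/K2CO3 then converts F7 into 8.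

Step 4 (epoxide to allylic alcohol). The aluminium amide may enolise or add to the vinylogous ester instead of rearranging the epoxide, the resulting enolate oxygen may open the epoxide internally, or proton removal may take place at the ring-side CH2 and lead to the conjugated tertiary allylic alcohol. The fallback sets out from 4 and returns at 6; it transposes an epoxy alcohol without any cationic or strongly basic step. SeO2 (cat.)/t-BuOOH oxidation of the (E)-methyl group of 4 should give the (E)-allylic alcohol F8. Sharpless asymmetric epoxidation (Ti(OiPr)4, L-(+)-diethyl tartrate, t-BuOOH, 4 Å molecular sieves, −20 °C) should give the (2S,3S)-epoxy alcohol F9. Appel-type iodination (I2, PPh3, imidazole) should give the epoxy iodide F10. Zn dust in refluxing EtOH should open F10 reductively to 6; the carbinol carbon is the untouched epoxide CH carbon, so its S configuration is kept.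

Step 8 (key step). DDQ may over-oxidise at the benzylic CH2 of the electron-rich product or at the allylic ether C–H, or the second ring may be dehydrogenated incompletely. The fallback sets out from 11 and returns at 13; it replaces hydride abstraction by selenation and selenoxide syn-elimination. PhSeCl/pyridine in CH2Cl2 at 0 °C should selenate C6 of each enolised ring to give the bis(6-formyl-6-phenylselanyl) compound F11 (a mixture of C6 epimers, which does not matter). H2O2 at 0 °C should oxidise selenium; syn-elimination toward C5 gives dienone 12, which tautomerises to 13.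

**Further compounds**
F1 | step 5 | 4-methoxybenzyl prenyl ether (1-methoxy-4-{[(3-methylbut-2-en-1-yl)oxy]methyl}benzene) | COc1ccc(COCC=C(C)C)cc1
F2 | step 5 | (2S)-2-{[(4-methoxybenzyl)oxy]methyl}-3,3-dimethyloxirane | COc1ccc(COC[C@@H]2OC2(C)C)cc1
F3 | step 5 | 2-[(2S)-2-{[(3S)-3-hydroxy-4-[(4-methoxybenzyl)oxy]-2-methylbutan-2-yl]oxy}-3-methylbut-3-en-1-yl]-3-methoxycyclohex-2-en-1-one | C=C(C)[C@H](CC1=C(OC)CCCC1=O)OC(C)(C)[C@@H](O)COCc1ccc(OC)cc1
F4 | step 5 | tert-butyldimethylsilyl ether of F3 | C=C(C)[C@H](CC1=C(OC)CCCC1=O)OC(C)(C)[C@@H](O[Si](C)(C)C(C)(C)C)COCc1ccc(OC)cc1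
F5 | step 5 | primary alcohol from F4 (4-methoxybenzyl group removed; (3S)-silyloxy) | C=C(C)[C@H](CC1=C(OC)CCCC1=O)OC(C)(C)[C@@H](O[Si](C)(C)C(C)(C)C)CO
F6 | step 5 | (2R)-2-[(tert-butyldimethylsilyl)oxy]-3-{[(2S)-1-(2-methoxy-6-oxocyclohex-1-en-1-yl)-3-methylbut-3-en-2-yl]oxy}-3-methylbutanal | C=C(C)[C@H](CC1=C(OC)CCCC1=O)OC(C)(C)[C@@H](O[Si](C)(C)C(C)(C)C)C=O
F7 | step 5 | 2-[(2S)-2-[(tert-butyldimethylsilyl)oxy]-3-{[(2S)-1-(2-methoxy-6-oxocyclohex-1-en-1-yl)-3-methylbut-3-en-2-yl]oxy}-3-methylbutyl]cyclohexane-1,3-dione | C=C(C)[C@H](CC1=C(OC)CCCC1=O)OC(C)(C)[C@@H](O[Si](C)(C)C(C)(C)C)CC1C(=O)CCCC1=O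
F8 | step 4 | 2-[(2E)-4-hydroxy-3-methylbut-2-en-1-yl]-3-methoxycyclohex-2-en-1-one | COC1=C(C/C=C(\C)CO)C(=O)CCC1
F9 | step 4 | 2-{[(2S,3S)-3-(hydroxymethyl)-3-methyloxiran-2-yl]methyl}-3-methoxycyclohex-2-en-1-one | COC1=C(C[C@@H]2O[C@@]2(C)CO)C(=O)CCC1
F10 | step 4 | 2-{[(2S,3R)-3-(iodomethyl)-3-methyloxiran-2-yl]methyl}-3-methoxycyclohex-2-en-1-one | COC1=C(C[C@@H]2O[C@@]2(C)CI)C(=O)CCC1
F11 | step 8 | bis[6-formyl-3-methoxy-6-(phenylselanyl)cyclohex-2-en-1-one] analogue of 11 (S,S side chain, C6 epimers) | C=C(C)[C@H](CC1=C(OC)CCC(C=O)([Se]c2ccccc2)C1=O)OC(C)(C)[C@@H](O[Si](C)(C)C(C)(C)C)CC1=C(OC)CCC(C=O)([Se]c2ccccc2)C1=O
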